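**Retrosynthetic overview**
1. The last bond made is C4 (pyran ring C, upper unit) to C6 (benzo ring D, lower unit). Cutting it gives two molecules of one monomer, a 2,3-trans-3,4-trans flavan-3,4-diol: one ionises at C4, the other attacks through C6. No ring forms here.
2. The C4 carbinol of the monomer goes back to the C4 ketone of the (2R,3R)-dihydroflavonol. Reduction and dimerisation share one flask and run on free phenols.
3. Each pyran ring (C in the upper unit, F in the lower) is cut at O1–C2 and C3–O back to a 2'-hydroxychalcone: oxygenation at Cα/Cβ, then 6-endo attack of the 2'-phenol on Cβ. This is the plant's chalcone → dihydroflavonol ring closure, done in one flask and enantioselectively on the unprotected 2'-phenol.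
4. The chalcone is cut at Cα=Cβ into an acetophenone (rings A and D) and a benzaldehyde (rings B and E).
5. Ring order: the benzene rings are bought; both pyran rings are made by the same operation at the monomer stage; the units are joined afterwards.

Assumption: the SMILES is read as fisetinidol-(4β→6)-mollisacacidin, upper unit 2R,3S,4S (2,3-trans-3,4-cis), lower unit 2R,3S,4R (2,3-trans-3,4-trans); Oxone is counted as its active salt KHSO5.

**Step 1**
Reactants: 1 4'-benzyloxy-2'-hydroxyacetophenone; 2 3,4-bis(benzyloxy)benzaldehyde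
Product: 4 (E)-4'-benzyloxy-2'-hydroxy-3,4-bis(benzyloxy)chalcone, via aldol adduct 3 (not isolated)
Conditions: KOH (50% aq, 5 equiv), EtOH, 20 °C, 48 h; then 1 M HCl to pH 3
Reagents that add atoms: none
Why: Claisen–Schmidt (crossed aldol) condensation, in which the enolate of 1 adds to the non-enolisable aldehyde 2 and the aldol 3 loses water (E1cB) to the favoured (E)-enone, which stays open-chain because the chelated 2'-phenoxide is a poor Michael donor; no stereocentre is formed.

**Step 2**
Reactants: 4 (E)-4'-benzyloxy-2'-hydroxy-3,4-bis(benzyloxy)chalcone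
Product: 6 (2R,3R)-7,3',4'-tri-O-benzylfustin, via (αR,βS)-epoxychalcone 5 (not isolated)
Conditions: L-series Shi diacetate ketone (4,5-di-O-acetyl-1,2-O-isopropylidene-β-L-erythro-2,3-hexodiulo-2,6-pyranose, 0.3 equiv), Oxone (2KHSO5·KHSO4·K2SO4), NaHCO3, Bu4NHSO4 (cat.), MeCN/dimethoxymethane/aq Na2EDTA, 0 °C, pH 8; Na2S2O3 quench; then DBU (0.2 equiv), THF, 0 °C, Ar
Reagents that add atoms: potassium peroxymonosulfate (active salt of Oxone), [K+].[O-]S(=O)(=O)OO
Why: Proposed new method: the chiral dioxirane epoxidises the electron-rich cinnamoyl C=C of 4 through the spiro transition state of the Shi epoxidation while the carbonyl-chelated 2'-OH stays protonated at pH 8, the L-series ketone being chosen to give the (αR,βS)-epoxide 5 (mirror image of the sense the D-series ketone shows with (E)-cinnamates), and catalytic DBU then lets the 2'-phenoxide open 5 in 6-endo mode at the benzylic Cβ with inversion, so that C3 keeps the R configuration of Cα and C2 becomes R (2,3-trans); the closest known reactions are the Shi epoxidation of (E)-cinnamates, the dimethyldioxirane epoxidation of free 2'-hydroxychalcones and the base-induced closure of such epoxides to trans-3-hydroxyflavanones (epoxide branch of the Algar–Flynn–Oyamada reaction).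

**Step 3**
Reactants: 6 (2R,3R)-7,3',4'-tri-O-benzylfustin
Product: 7 (+)-fustin
Conditions: H2 (1 atm), Pd/C (10 wt%), EtOAc/MeOH 1:1, 20 °C
Reagents that add atoms: none
Why: Heterogeneous hydrogenolysis of the three aryl benzyl ethers, which leaves the electron-rich chromanone carbonyl and the C2 and C3 stereocentres untouched at one atmosphere and room temperature.

**Step 4**
Reactants: 7 (+)-fustin (two molecules)
Product: 10 fisetinidol-(4β→6)-mollisacacidin (target), via (+)-mollisacacidin 8 (not isolated), via C4 benzylic cation 9 (not isolated)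
Conditions: NaBH4 (3 equiv), H2O/EtOH 4:1, 0 → 20 °C, N2; then HCl to 0.1 M, 20 °C, 48 h, stopped at about half conversion of 8; Sephadex LH-20 (EtOH), then C18 HPLC
Reagents that add atoms: none
Why: Hydride adds axially from the β face to the C4 carbonyl of 7 to give the 3,4-trans diol 8 (4R), and in dilute acid part of 8 ionises to the cation 9 (stabilised by O1 and the 7-OH), which is captured by C6 of a second molecule of 8 (para to O1, ortho to 7-OH, less hindered than C8) in the biomimetic Friedel–Crafts-type flavan-4-yl condensation; pseudo-axial attack on the β face, syn to the 3-OH, sets the 4S (3,4-cis) centre of 10, and the 4α epimer formed alongside is removed by chromatography.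

**Compound list**
1 | 1-[4-(benzyloxy)-2-hydroxyphenyl]ethan-1-one | CC(=O)c1ccc(OCc2ccccc2)cc1O | starting material
2 | 3,4-bis(benzyloxy)benzaldehyde | O=Cc1ccc(OCc2ccccc2)c(OCc2ccccc2)c1 | starting material
3 | 1-[4-(benzyloxy)-2-hydroxyphenyl]-3-[3,4-bis(benzyloxy)phenyl]-3-hydroxypropan-1-one (racemic aldol adduct) | O=C(CC(O)c1ccc(OCc2ccccc2)c(OCc2ccccc2)c1)c1ccc(OCc2ccccc2)cc1O | intermediate (not isolated)
4 | (E)-1-[4-(benzyloxy)-2-hydroxyphenyl]-3-[3,4-bis(benzyloxy)phenyl]prop-2-en-1-one | O=C(/C=C/c1ccc(OCc2ccccc2)c(OCc2ccccc2)c1)c1ccc(OCc2ccccc2)cc1O | intermediate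
5 | [(2R,3S)-3-[3,4-bis(benzyloxy)phenyl]oxiran-2-yl][4-(benzyloxy)-2-hydroxyphenyl]methanone | O=C(c1ccc(OCc2ccccc2)cc1O)[C@@H]1O[C@H]1c1ccc(OCc2ccccc2)c(OCc2ccccc2)c1 | intermediate (not isolated)
6 | (2R,3R)-7-(benzyloxy)-2-[3,4-bis(benzyloxy)phenyl]-3-hydroxy-2,3-dihydro-4H-chromen-4-one | O=C1c2ccc(OCc3ccccc3)cc2O[C@H](c2ccc(OCc3ccccc3)c(OCc3ccccc3)c2)[C@H]1O | intermediate
7 | (2R,3R)-2-(3,4-dihydroxyphenyl)-3,7-dihydroxy-2,3-dihydro-4H-chromen-4-one, (+)-fustin | O=C1c2ccc(O)cc2O[C@H](c2ccc(O)c(O)c2)[C@H]1O | intermediate
8 | (2R,3S,4R)-2-(3,4-dihydroxyphenyl)-3,4-dihydro-2H-chromene-3,4,7-triol, (+)-mollisacacidin | Oc1ccc2c(c1)O[C@H](c1ccc(O)c(O)c1)[C@@H](O)[C@@H]2O | intermediate (not isolated)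
9 | (2R,3S)-2-(3,4-dihydroxyphenyl)-3,7-dihydroxy-3,4-dihydro-2H-chromen-4-ylium (O-protonated ring A quinone methide) | Oc1ccc2c(c1)O[C@H](c1ccc(O)c(O)c1)[C@@H](O)[CH+]2 | intermediate (not isolated)
10 | (2R,3S,4S)-2-(3,4-dihydroxyphenyl)-4-[(2R,3S,4R)-2-(3,4-dihydroxyphenyl)-3,4,7-trihydroxy-3,4-dihydro-2H-chromen-6-yl]-3,4-dihydro-2H-chromene-3,7-diol | Oc1ccc2c(c1)O[C@H](c1ccc(O)c(O)c1)[C@@H](O)[C@H]2c1cc2c(cc1O)O[C@H](c1ccc(O)c(O)c1)[C@@H](O)[C@@H]2O | target

**Totals**
Total steps: 4. Longest linear sequence: 4 steps (1 or 2 → 4 → 6 → 7 → 10).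

**Steps most likely to fail, with fallbacks**

Step 2 (most risky). The free 2'-phenol may be attacked by the dioxirane, the epoxide may close 5-exo to an aurone-type product, or the facial sense or ee may disappoint. A cis-dihydroflavonol by-product must be removed, not equilibrated, because its C3 epimerisation would lead to the enantiomer. The fallback sets out from 4 and changes the oxygen transfer from an electrophilic dioxirane on a free phenol to a nucleophilic peroxide on a masked phenol. Compound 4 is treated with MOMCl and iPr2NEt in CH2Cl2 to give the 2'-O-methoxymethyl chalcone F1. F1 is epoxidised under Julia–Colonna conditions (poly-L-leucine, urea–H2O2, DBU, THF), where the L-polymer gives the (αR,βS) sense, to the 2'-O-methoxymethyl epoxychalcone F2. HCl in MeOH then removes the methoxymethyl group, and the freed phenol closes ring C at Cβ to give 6, where the route is rejoined.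

Step 4. The cation 9 is attacked on both faces. By analogy with other resorcinol-type nucleophiles the 4α (3,4-trans) dimer should exceed the target, by an estimated 2:1. Trimers form at higher conversion, and the C4–OH of the lower unit can epimerise by ionisation and water return. Partial conversion with recovery of 8 limits the last two problems. Dimers built from the minor enantiomer are diastereomers and are removed in the same chromatography. The fallback sets out from 7 and separates the electrophile and nucleophile roles. Compound 7 is reduced as before, but (+)-mollisacacidin 8 is isolated. One part is thiolysed with PhCH2SH in AcOH to 4-benzylsulfanyl-fisetinidol F3 (both C4 epimers are usable). F3 is then activated with AgBF4 in THF at 0 °C in the presence of 4 equiv of 8. Cation 9 forms under non-acidic conditions in which the 3,4-diol of nucleophile and product does not ionise, so only the two C4-epimeric (4→6) dimers arise. Facial selectivity stays substrate-controlled, and 10 is separated from its 4α epimer as before.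

Step 3. The C4 carbonyl may be over-reduced or the benzylic O1–C2 bond hydrogenolysed. The fallback sets out from 6 and comes back at 7. It replaces hydrogenolysis by a non-reductive Lewis-acid dealkylation: BCl3 with pentamethylbenzene as benzyl-cation scavenger, CH2Cl2, −78 °C, then MeOH. No new compound F0 arises on this detour.

**Further compounds**
F1 | step 2 | (E)-1-[4-(benzyloxy)-2-(methoxymethoxy)phenyl]-3-[3,4-bis(benzyloxy)phenyl]prop-2-en-1-one | O=C(/C=C/c1ccc(OCc2ccccc2)c(OCc2ccccc2)c1)c1ccc(OCc2ccccc2)cc1OCOC
F2 | step 2 | [(2R,3S)-3-[3,4-bis(benzyloxy)phenyl]oxiran-2-yl][4-(benzyloxy)-2-(methoxymethoxy)phenyl]methanone | O=C(c1ccc(OCc2ccccc2)cc1OCOC)[C@@H]1O[C@H]1c1ccc(OCc2ccccc2)c(OCc2ccccc2)c1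
F0 | step 3 | none | none
F3 | step 4 | (2R,3R)-4-(benzylsulfanyl)-2-(3,4-dihydroxyphenyl)-3,4-dihydro-2H-chromene-3,7-diol (C4 epimers, C2 and C3 as in 8) | Oc1ccc2c(c1)O[C@H](c1ccc(O)c(O)c1)[C@@H](O)C2SCc1ccccc1
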